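The readings are simulated from invented constants; scatter was added.

in all of them: starting material 0.0050 M

|  | partner | reagent | protic impurity | remark | time |
|---|---|---|---|---|---|
| Wednesday's | 9 mM | 5.3 mM | 5 mM | run made earlier |  |
| Sunday's | 9 mM | 9.4 mM | 5 mM | run made earlier |  |
| Saturday's | 9 mM | 9.5 mM | 5 mM | run made earlier |  |
| winter | 9.00 mM | 6.50 mM | 5.00 mM |  | 3.0 min |
| spring | 9.00 mM | 13.0 mM | 5.00 mM |  | 3.0 min |

| run | time / s | product / % | starting material / % | open intermediate / % |
|---|---|---|---|---|
| Wednesday's | 10.0 | 1 | 48 | 45 |
| Wednesday's | 15.0 | 7 | 46 | 47 |
| Wednesday's | 25.0 | 14 | 34 | 52 |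
| Wednesday's | 50.0 | 21 | 28 | 41 |
| Wednesday's | 90.0 | 32 | 33 | 39 |
| Sunday's | 20.0 | 20 | 16 | 66 |
| Sunday's | 40.0 | 43 | 6 | 57 |
| Sunday's | 50.0 | 47 | 5 | 49 |
| Sunday's | 80.0 | 58 | 6 | 39 |
| Sunday's | 90.0 | 64 | 4 | 40 |
| Saturday's | 20.0 | 22 | 12 | 67 |
| Saturday's | 40.0 | 39 | 6 | 54 |
| Saturday's | 50.0 | 48 | 5 | 50 |
| Saturday's | 80.0 | 59 | 3 | 40 |
| Saturday's | 90.0 | 63 | 2 | 33 |

(each reading ± 2 percentage points)

- what was read earlier has a scatter of 2 percentage points, one standard deviation
- a reading or a percentage of product counts all its forms, free or not

1. which of these there is most of at the end, counted by the starting material in it, winter (open intermediate / product / starting material)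
2. which of these there is most of at the end, counted by the starting material in it, spring (open intermediate / product / starting material)
3. the largest of these amounts at the end, in percent of the starting material charged, winter
4. the largest of these amounts at the end, in percent of the starting material charged, spring

- In a one-step world a reagent opens a starting material and the story ends. Wednesday's charge of 1.06 reagent per starting material should then have cleared that flask, yet Wednesday's last two readings still averaged 30.5% starting material.
- At Wednesday's last reading, opened share plus product came to 99.0%, which stood below that charge by 7 percentage points and did not exceed it, so I took each product to cost a second reagent and left that gap unexplained.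
- For winter I therefore carried 1.30: the reagent number, reagent charged per starting material charged, c(reagent)/c(starting material). It is the ceiling on opened share plus product, with reagent as limiting reagent.
- Starting material stood at 30.5% for Wednesday's 1.06 and at 3.75% for the 1.89 of Sunday's and Saturday's runs. I assumed first-order decay in reagent used, which left 16.6% in winter.
- The ceiling then gave winter 46.6% product, ahead of 36.8% open intermediate.
- One number was not enough: Sunday's last reading summed to 160% against 1.88, so there the clock counted too. Spring's 2.60 lies above two, so I named no spring figure.
- The forecast said product at 60% (51% to 68%) for winter and product at 80% (70% to 92%) for spring, noting: “Spring should resemble Sunday's and Saturday's runs, but the excess reagent is untested”. Its winter figure differed from mine.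

    starting material + reagent → open intermediate (k = 25.3 M⁻¹ s⁻¹)
    reagent + partner → second intermediate (k = 8.48 M⁻¹ s⁻¹)
    open intermediate + second intermediate → product (k = 9.95 M⁻¹ s⁻¹)
    crystals ⇌ product, rate k4*(cs4 - [product]) while solid is left; crystals form when [product] > cs4 (solubility = 1.60 mM, k = 0.678 s⁻¹)
    partner + protic impurity → quenched reagent (k = 25.0 M⁻¹ s⁻¹)

- Winter gave product at 46.5%, and spring gave product at 84.8%; the forecast's winter figure stood 13 points high.
- Winter's opened share plus product was 128% against 1.30; with the forecast's product it would be 142%.
- Spring with 0.020 M protic impurity kept 2.60, but its opened share plus product reached 132%, matching the 1.32 of reagent used per starting material charged.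
- That neighbour ended with 31.9% product and 68.1% open intermediate.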